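## The problem

CNP0126182.2 is a trans-fused hydroazulene acetate. The numbering used below is C1–C7 for the seven-membered ring (exocyclic methylene on C1, hydroxyls on C2 and C5, side chain on C4), C6–C10 for the five-membered ring (C8=C9, methyl and hydroxyl on C10) and C11–C15 for the chain (C11 methyl, C12 acetate, C14=C15 prenyl end); β is the face of H7 and the C10 methyl group, α the face of H6, the C4 chain and the C5 and C10 oxygens. A synthesis has to join a seven- to a five-membered ring with a trans fusion and set eight stereocentres: C2, C4, C5, C6, C7 and C10 in the bicycle and the syn pair C11/C12 in the chain. The chain pair is too far from the rings to be relayed, so ring and chain must each be made enantioenriched and then joined. Within the bicycle C10 can steer the face on which C7 is built, C7 can fix C4, and C4 and C10 can bias the C5 carbonyl; C2 lies 1,3 to both C4 and C7 and is the centre least reliably set by the substrate. The tertiary allylic alcohol at C10, the doubly allylic C7–H, the allylic alcohol beside the exocyclic methylene and the single acetate among three free hydroxyls exclude strong acid, late strong base and any unselective acylation at the end. The feature that opens the key step is that the oxygens on C2 and C5 are 1,4-related across the C3–C4 bond. If C1=C2 and C5=C6 are written as enol ether double bonds, the seven-membered ring is a cyclohepta-1,4-diene whose C3–C4 bond is the bond made when a cis-divinylcyclopropane (ring C1, C6, C7, fused to the five-membered ring through C6–C7) undergoes Cope rearrangement with loss of a C1–C6 bond that the target lacks.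

## Retrosynthesis

C5–H, C6–H and O–Si bonds (32 ⇒ 31 ⇒ 30 ⇒ 28). The last operations only add hydrogen to C5 and C6 and remove silicon: 32 comes from its C10 triethylsilyl ether 31, 31 from the trans-fused C5 ketone 30, and 30 from the C5=C6 enol silane 28. This is preferred to any late C–C bond formation because the acetate, the exocyclic alkene and C8=C9 are then already in place. The forward steps must protonate C6 on the α face (by equilibration) and deliver hydride to C5 from the β face without touching the acetate.

C1=CH2 carbon and C2–H (28 ⇒ 27 ⇒ 24). The exocyclic carbon and the C2 carbinol are traced to the C1=C2 enol silane of the hydroazulene 24 through the methylene enone 27. C2 is reduced before C5 is unmasked, so that no free hydroxyl sits across the ring when the enone is present. The Mannich step must choose the trisubstituted C1=C2 enol ether over the tetrasubstituted C5=C6 one, and the C2 reduction needs reagent control.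

C3–C4 (24 ⇒ 23), the key disconnection. Cutting C3–C4 while closing C1–C6 turns the hydroazulene bis(enol silane) 24 into the bicyclo[3.1.0]hexene 23. This cut is preferred to C4–C5 or C4–C11 cuts because it removes the seven-membered ring and the C4 stereocentre in one step and leaves both oxygens where the target needs them. The forward Cope rearrangement must run through the boat transition state with a Z enol ether at C5, so that C7 dictates C4.

Enol ethers and C8=C9 (23 ⇒ 22 ⇒ 21 ⇒ 20). The two silyl enol ethers come from the cyclopropyl diketone 22, and the C8=C9 alkene from a C9 oxygen (21, 20). The alkene is made at this point because the C9 hydroxyl is then the only free hydroxyl in the molecule; a late dehydration would need an extra orthogonal protecting group. Enolisation must be soft, since the acetate is already present.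

C1–C6 and C1–C7 (20 ⇒ 18 + 16). The cyclopropane is cut to the enone 18 and the acetonyl sulfonium salt 16 (from chloroacetone 15). An ylide addition is chosen over a carbenoid because the alkene is electron-poor and because the acetyl group then arrives exo, cis to the C6 acyl group. The forward step must add C1 on the α face, anti to the C10 methyl and the C9 silyloxy group.

C5–C6 (18 ⇒ 7 + 14). The enone is cut between ring and chain into the vinyl triflate 7 and the aldehyde 14. This replaces a conjugate addition followed by dehydrogenation, which would be regiochemically ambiguous at C4 versus C6 and would not relate C10 to the chain stereocentres. The coupling must tolerate an acetate and two silyl ethers.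

Ring fragment (7 ⇒ 6 ⇒ 5 ⇒ 4 ⇒ 3 ⇒ 2 ⇒ 1). The triflate is traced through the trans-diol ketone 5 and the epoxy ketone 4 to 2-methylcyclopent-2-en-1-one 1. One catalytic reduction sets the absolute configuration; directed epoxidation and inverting epoxide opening set C10 and place the C9 oxygen trans to the C10 oxygen.

Chain fragment (14 ⇒ 13 ⇒ 12 ⇒ 11 ⇒ 9 + 10; 9 ⇒ 8). The syn C11/C12 pair is made in one C11–C12 bond formation between 4-methylpent-3-enal 9 (from the alcohol 8) and the Z-crotylboronate 10. The vinyl group of 11 then becomes C4 and the C5 aldehyde; the acetate is installed at once (12) and carried to the end.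

## Roads not taken

Alternative 1: The cut is the C6–C7 bond, reached by a Wagner–Meerwein shift in a cis-decalin from a chiral-pool cyclohexenone. Forward, ionisation of an equatorial C7 sulfonate makes C6 migrate from C1 to C7, one six-membered ring contracts, the other expands, and the C1 cation loses a methyl proton to give the hydroazulene A1. Its merits are real: ring fusion, exocyclic methylene and C4 configuration come from a stereospecific, antiperiplanar migration and a cheap chiral starting material. In ring-fusion control it is better than the chosen plan, which has to equilibrate C6. Its weak points for this target are what A1 lacks: there is no oxygen on C2 (a late allylic oxidation next to a doubly allylic C7–H), the C9/C10 acetonide still has to become C8=C9 by late dehydration, and the chain ends at C12, so C12 and the prenyl group must be added later under weak 1,2-induction. The chosen plan sets against this a key step that delivers both ring oxygens at the right carbons and a chain that arrives complete, with C11/C12 fixed by a catalyst.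

Alternative 2: The cut is C4–C11. A C11 radical generated from a bromoacetal on the C5 oxygen under tin hydride conditions adds 5-exo to C4 of a C3=C4 alkene and gives the cis-fused acetal A2. The tether guarantees the cis C4/C5 relationship, which the chosen plan reaches only in two separate steps, and the cyclisation type is dependable. Against it: the radical step creates C11 with only modest control, C12 must then be made by adding a prenyl nucleophile to the unmasked lactol, and opening the acetal frees C5–OH and C12–OH together, so the acetate cannot be placed selectively without more protection steps. The alternative also presupposes a complete hydroazulene with the C3=C4 alkene, so it solves the chain but not the ring. The chosen plan forms the ring and sets C4 in the same step and never has to distinguish C5–OH from C12–OH.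

Alternative 3: The cut is C4–C5. A tethered 2-(alkoxycarbonyl)allylboronate adds through its γ-carbon C4 to a C5 aldehyde, closes the seven-membered ring and lactonises to the methylene lactone A3. It forms the ring and the cis C4/C5 pair in one closed transition state and is comparable to the chosen key step in that respect. Its weakness lies after A3: C11 must be set by conjugate reduction of the methylene lactone, C12 by addition of a prenyl group to the lactone carbonyl followed by reduction, both late and substrate-controlled, and the resulting C5/C12 diol again needs selective acetylation. The cyclisation precursor also has to carry the trans-related C6/C7 centres, the C1 methylene and the C2 oxygen on an open chain. The chosen plan has to set against this only the later adjustment of C5 and C6, for which a thermodynamic and a steric argument are available.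

Key step: step 19

Remark: the target is taken exactly as the given SMILES, i.e. the trans-fused (2R,4S,5R,6R,7R,10S,11S,12S) isomer in the numbering defined above; 4-methylpent-3-en-1-ol and the Z-crotylboronate are used as the commercial sources of the chain carbons.

## Route

Step 1
Reactants: 1 2-methylcyclopent-2-en-1-one
Product: 2 (R)-2-methylcyclopent-2-en-1-ol
Conditions: (S)-2-methyl-CBS-oxazaborolidine (10 mol %), BH3·SMe2, THF, −20 °C; MeOH quench
Reagents that add atoms: none
Why: Corey–Bakshi–Shibata reduction; the 2-methylvinyl arm acts as the large group, so the (S)-catalyst should give the (R)-allylic alcohol, which fixes the absolute configuration of the ring fragment.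

Step 2
Reactants: 2 (R)-2-methylcyclopent-2-en-1-ol
Product: 3 (1R,2R,5S)-1-methyl-6-oxabicyclo[3.1.0]hexan-2-ol (epoxide cis to the hydroxyl)
Conditions: VO(acac)2 (2 mol %), t-BuOOH, CH2Cl2, 0 °C to rt
Reagents that add atoms: tert-butyl hydroperoxide, CC(C)(C)OO
Why: Hydroxyl-directed epoxidation through a vanadium alkoxide–peroxide complex delivers oxygen to the alkene face cis to the hydroxyl and so sets the C10 oxygen relative to the carbinol.

Step 3
Reactants: 3 (1R,2R,5S)-1-methyl-6-oxabicyclo[3.1.0]hexan-2-ol
Product: 4 (1S,5S)-1-methyl-6-oxabicyclo[3.1.0]hexan-2-one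
Conditions: Dess–Martin periodinane, NaHCO3, CH2Cl2, 0 °C to rt
Reagents that add atoms: none
Why: Dess–Martin oxidation of the secondary alcohol; the new carbonyl becomes C6 and deactivates the neighbouring tertiary epoxide carbon C10 toward ionisation.

Step 4
Reactants: 4 (1S,5S)-1-methyl-6-oxabicyclo[3.1.0]hexan-2-one
Product: 5 (2S,3R)-2,3-dihydroxy-2-methylcyclopentan-1-one (trans-diol)
Conditions: HClO4 (cat.), THF/H2O, rt
Reagents that add atoms: water, O
Why: Acid-catalysed epoxide hydrolysis; water attacks the protonated epoxide in SN2 fashion at the secondary carbon C9 (inversion) because the tertiary carbon is next to the carbonyl, giving the trans-diol, and C10 has no hydrogen, so the β-hydroxy ketone cannot dehydrate.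

Step 5
Reactants: 5 (2S,3R)-2,3-dihydroxy-2-methylcyclopentan-1-one
Product: 6 (2S,3R)-2-methyl-2,3-bis(triethylsilyloxy)cyclopentan-1-one
Conditions: TESOTf, 2,6-lutidine, CH2Cl2, −78 to 0 °C
Reagents that add atoms: triethylsilyl trifluoromethanesulfonate, CC[Si](CC)(CC)OS(=O)(=O)C(F)(F)F
Why: Silylation with a silyl triflate and a hindered pyridine base protects the secondary and the tertiary hydroxyl in one operation; the base is too weak to enolise the ketone.

Step 6
Reactants: 6 (2S,3R)-2-methyl-2,3-bis(triethylsilyloxy)cyclopentan-1-one
Product: 7 (4R,5S)-5-methyl-4,5-bis(triethylsilyloxy)cyclopent-1-en-1-yl trifluoromethanesulfonate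
Conditions: KN(SiMe3)2, THF, −78 °C; PhNTf2, −78 to 0 °C
Reagents that add atoms: N-phenylbis(trifluoromethanesulfonimide), O=S(=O)(N(c1ccccc1)S(=O)(=O)C(F)(F)F)C(F)(F)F
Why: Enolate O-triflation; C10 is quaternary, so the ketone can enolise only toward C7 and the C6=C7 vinyl triflate forms regiospecifically.

Step 7
Reactants: 8 4-methylpent-3-en-1-ol
Product: 9 4-methylpent-3-enal
Conditions: Dess–Martin periodinane, NaHCO3, CH2Cl2, 0 °C; cold solution used at once
Reagents that add atoms: none
Why: Buffered Dess–Martin oxidation gives the β,γ-unsaturated aldehyde under neutral conditions, which avoids migration of the alkene into conjugation.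

Step 8
Reactants: 9 4-methylpent-3-enal; 10 2-[(2Z)-but-2-en-1-yl]-4,4,5,5-tetramethyl-1,3,2-dioxaborolane
Product: 11 (3S,4S)-3,7-dimethylocta-1,6-dien-4-ol
Conditions: (R)-3,3′-bis(2,4,6-triisopropylphenyl)-1,1′-binaphthyl-2,2′-diyl hydrogen phosphate (5 mol %), 4 Å MS, toluene, −30 °C; aqueous work-up
Reagents that add atoms: none
Why: Chiral phosphoric acid-catalysed crotylboration through a closed chair transition state; the Z-crotyl geometry gives the syn C11/C12 pair and the (R)-catalyst should direct addition to the Re face of the aldehyde, giving the 4S carbinol (the antipodal catalyst would give the enantiomer).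

Step 9
Reactants: 11 (3S,4S)-3,7-dimethylocta-1,6-dien-4-ol
Product: 12 (3S,4S)-3,7-dimethylocta-1,6-dien-4-yl acetate
Conditions: Ac2O, pyridine, DMAP (cat.), CH2Cl2, rt
Reagents that add atoms: acetic anhydride, CC(=O)OC(C)=O
Why: DMAP-catalysed acetylation; the acetate of the target is installed here because every later step is chosen to tolerate it.

Step 10
Reactants: 12 (3S,4S)-3,7-dimethylocta-1,6-dien-4-yl acetate
Product: 13 (3S,4S)-1-hydroxy-3,7-dimethyloct-6-en-4-yl acetate
Conditions: 9-BBN, THF, 0 °C to rt; aq. NaOAc, H2O2, 0 °C
Reagents that add atoms: hydrogen peroxide, OO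
Why: Hydroboration–oxidation; 9-BBN selects the monosubstituted over the trisubstituted alkene and places boron on the terminal carbon, and the acetate-buffered oxidation spares the ester.

Step 11
Reactants: 13 (3S,4S)-1-hydroxy-3,7-dimethyloct-6-en-4-yl acetate
Product: 14 (3S,4S)-3,7-dimethyl-1-oxooct-6-en-4-yl acetate
Conditions: Dess–Martin periodinane, NaHCO3, CH2Cl2, rt
Reagents that add atoms: none
Why: Dess–Martin oxidation of the primary alcohol to the C5 aldehyde; the α-carbon is a methylene, so nothing can epimerise.

Step 12
Reactants: 15 chloroacetone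
Product: 16 dimethyl(2-oxopropyl)sulfonium chloride
Conditions: Me2S, acetone, rt
Reagents that add atoms: dimethyl sulfide, CSC
Why: SN2 alkylation of the sulfide by the α-chloro ketone gives the acyl-stabilised sulfonium salt that will carry C1, C2 and C3.

Step 13
Reactants: 7 (4R,5S)-5-methyl-4,5-bis(triethylsilyloxy)cyclopent-1-en-1-yl trifluoromethanesulfonate; 14 (3S,4S)-3,7-dimethyl-1-oxooct-6-en-4-yl acetate
Product: 17 (3S,4S)-1-hydroxy-3,7-dimethyl-1-[(4R,5R)-5-methyl-4,5-bis(triethylsilyloxy)cyclopent-1-en-1-yl]oct-6-en-4-yl acetate (both epimers at the new carbinol, C5 of the target)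
Conditions: CrCl2, NiCl2 (cat.), DMF, rt
Reagents that add atoms: none
Why: Nozaki–Hiyama–Kishi coupling; nickel inserts into the vinyl triflate, the alkenyl group passes to chromium and adds to the aldehyde, forming C5–C6 in the presence of the acetate and silyl ethers, and the C5 epimers converge in the next step.

Step 14
Reactants: 17 allylic alcohol from step 13
Product: 18 (3S,4S)-3,7-dimethyl-1-[(4R,5R)-5-methyl-4,5-bis(triethylsilyloxy)cyclopent-1-en-1-yl]-1-oxooct-6-en-4-yl acetate (C5 ketone conjugated with C6=C7)
Conditions: Dess–Martin periodinane, NaHCO3, CH2Cl2, rt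
Reagents that add atoms: none
Why: Dess–Martin oxidation of the allylic alcohol gives the enone with the double bond fixed at C6=C7 by the origin of the triflate.

Step 15
Reactants: 18 enone from step 14; 16 dimethyl(2-oxopropyl)sulfonium chloride
Product: 20 (3S,4S)-1-[6-exo-acetyl-2-methyl-2,3-bis(triethylsilyloxy)bicyclo[3.1.0]hexan-1-yl]-3,7-dimethyl-1-oxooct-6-en-4-yl acetate (cyclopropane C1/C6/C7 on the α face, syn to the C10 silyloxy group and anti to the C9 silyloxy group; acetyl cis to the C6 acyl group), via sulfonium ylide 19 (not isolated)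
Conditions: K2CO3, MeCN, rt to 45 °C
Reagents that add atoms: none
Why: Michael-initiated ring closure of an acyl-stabilised sulfonium ylide (enone cyclopropanation): C1 adds to C7 and the enolate displaces Me2S to close C1–C6. The ylide should enter anti to the C10 methyl and the C9 silyloxy group on the β face, the C10 oxygen being the smaller flanking substituent on the α face, and the acetyl group takes the exo position away from the five-membered ring (an endo epimer would equilibrate at C1 under the basic conditions).

Step 16
Reactants: 20 cyclopropyl diketone from step 15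
Product: 21 (3S,4S)-1-[6-exo-acetyl-3-hydroxy-2-methyl-2-(triethylsilyloxy)bicyclo[3.1.0]hexan-1-yl]-3,7-dimethyl-1-oxooct-6-en-4-yl acetate (free C9 hydroxyl, β)
Conditions: HF·pyridine, pyridine, THF, 0 °C
Reagents that add atoms: none
Why: Selective desilylation; the secondary triethylsilyl ether is cleaved much faster than the hindered tertiary one under buffered fluoride, which frees only the C9 hydroxyl.

Step 17
Reactants: 21 C9 alcohol from step 16
Product: 22 (3S,4S)-1-[6-exo-acetyl-2-methyl-2-(triethylsilyloxy)bicyclo[3.1.0]hex-3-en-1-yl]-3,7-dimethyl-1-oxooct-6-en-4-yl acetate (C8=C9; cyclopropane syn to the silyloxy group)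
Conditions: Burgess reagent, toluene, 60 °C
Reagents that add atoms: none
Why: Burgess dehydration by syn elimination of the sulfamate ester; C10 is quaternary, so only a C8 hydrogen can be lost and the alkene forms at C8=C9, while the protected tertiary oxygen and the ketones are inert.

Step 18
Reactants: 22 alkene diketone from step 17
Product: 23 (1Z,3S,4S)-1-(tert-butyldimethylsilyloxy)-1-{6-exo-[1-(tert-butyldimethylsilyloxy)ethenyl]-2-methyl-2-(triethylsilyloxy)bicyclo[3.1.0]hex-3-en-1-yl}-3,7-dimethylocta-1,6-dien-4-yl acetate (cis-bis(silyloxyvinyl)cyclopropane)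
Conditions: TBSOTf, Et3N, CH2Cl2, −78 to 0 °C; non-aqueous work-up
Reagents that add atoms: tert-butyldimethylsilyl trifluoromethanesulfonate, CC(C)(C)[Si](C)(C)OS(=O)(=O)C(F)(F)F
Why: Soft enolisation with silyl triflate and amine; the acetyl group enolises toward its methyl (toward the cyclopropane is strained), the C5 ketone toward C4 (C6 has no hydrogen) with the Z geometry favoured by A(1,3) strain between C11 and the quaternary C6, and the acetate is not enolised under these conditions.

Step 19
Reactants: 23 cis-bis(silyloxyvinyl)cyclopropane from step 18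
Product: 24 (2S,3S)-2-[5,8-bis(tert-butyldimethylsilyloxy)-1-methyl-1-(triethylsilyloxy)-1,3a,6,7-tetrahydroazulen-7-yl]-6-methylhept-5-en-3-yl acetate (enol silanes at C1=C2 and C5=C6; C4, C7 and C10 as in the target)
Conditions: toluene, 80 °C
Reagents that add atoms: none
Why: Concerted [3,3] sigmatropic (Cope) rearrangement of a cis-1,2-divinylcyclopropane through the boat transition state in which both silyloxyvinyl groups lie over the three-membered ring; the closest known reaction type is the thermal rearrangement of cis-bis(silyloxyvinyl)cyclopropanes to cyclohepta-1,4-diene bis(enol silanes). The seven-membered ring closes by bonding of the two vinyl termini C3 and C4 while the strained C1–C6 bond opens, a ring expansion of the bicyclo[3.1.0]hexane to the bicyclo[5.3.0]decane driven by release of cyclopropane strain. C4 is the only new stereocentre: in the boat the C4 hydrogen (cis to C6 on the Z enol ether) points toward H7 and C11 points outward, so H4 ends cis to H7 and the side chain cis to C8, as in the target; C7 and C10 pass through unchanged. The step needs the two vinyl groups cis, which the exo acetyl group and the C6 ring fusion secure. It needs the Z enol ether at C5, which A(1,3) strain against quaternary C6 secures under the equilibrating enolisation of step 18. It needs regio-defined enol ethers, which follow because neither ketone can enolise toward the cyclopropane. The C8=C9 alkene is trans to both vinyl groups across the cyclopropane and cannot enter a competing Cope pathway.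

Step 20
Reactants: 24 hydroazulene bis(enol silane) from step 19
Product: 27 (2S,3S)-2-[8-(tert-butyldimethylsilyloxy)-1-methyl-4-methylidene-5-oxo-1-(triethylsilyloxy)-1,3a,4,5,6,7-hexahydroazulen-7-yl]-6-methylhept-5-en-3-yl acetate (methylene enone; C5=C6 enol silane intact), via Mannich base 25 (not isolated), via methiodide 26 (not isolated)
Conditions: Me2N=CH2+ I−, CH2Cl2, 0 °C to rt; MeI, rt; sat. aq. NaHCO3
Reagents that add atoms: N,N-dimethylmethyleneiminium iodide (Eschenmoser's salt), C=[N+](C)C.[I-]; iodomethane, CI (retained only in intermediate 26)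
Why: Mannich reaction of the trisubstituted C1=C2 enol silane with the iminium salt (the tetrasubstituted C5=C6 enol ether would have to form a quaternary centre next to C10 and is left), then exhaustive methylation and E1cB loss of trimethylamine to the α-methylene ketone.

Step 21
Reactants: 27 methylene enone from step 20
Product: 28 (2S,3S)-2-[8-(tert-butyldimethylsilyloxy)-5-hydroxy-1-methyl-4-methylidene-1-(triethylsilyloxy)-1,3a,4,5,6,7-hexahydroazulen-7-yl]-6-methylhept-5-en-3-yl acetate (C2 carbinol R, hydroxyl β)
Conditions: (S)-2-methyl-CBS-oxazaborolidine (1 equiv), catecholborane, toluene, −78 °C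
Reagents that add atoms: none
Why: Corey–Bakshi–Shibata reduction under reagent control; the α-methylene arm C1 is the large group, so the (S)-catalyst should give the 2R alcohol by 1,2-reduction, and catecholborane at −78 °C leaves the alkenes, the acetate and the enol silane untouched.

Step 22
Reactants: 28 allylic alcohol from step 21
Product: 30 (2S,3S)-2-[5-hydroxy-1-methyl-4-methylidene-8-oxo-1-(triethylsilyloxy)-1,3a,4,5,6,7,8,8a-octahydroazulen-7-yl]-6-methylhept-5-en-3-yl acetate (trans-fused C5 ketone, H6 α), via cis-fused ketone 29 (not isolated)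
Conditions: Bu4NF, AcOH, THF, 0 °C; then DBU, toluene, rt
Reagents that add atoms: none
Why: Fluoride cleavage of the enol silane with kinetic protonation of C6 expected mainly on the open β face (cis-fused 29), then amidine-mediated enolate equilibration to the trans-fused ketone, in which C10 and the C4 side chain can both be pseudo-equatorial.

Step 23
Reactants: 30 trans-fused ketone from step 22
Product: 31 (2S,3S)-2-[5,8-dihydroxy-1-methyl-4-methylidene-1-(triethylsilyloxy)-1,3a,4,5,6,7,8,8a-octahydroazulen-7-yl]-6-methylhept-5-en-3-yl acetate (C5 hydroxyl α; all ring centres as in the target)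
Conditions: LiBH(s-Bu)3, THF, −78 °C; AcOH quench at −78 °C
Reagents that add atoms: none
Why: Bulky trialkylborohydride reduction; the hydride should enter C5 from the β face, away from the C10 triethylsilyloxy group and the C4 side chain on the α face, giving the α alcohol cis to the side chain, and the low temperature keeps the acetate in place.

Step 24
Reactants: 31 diol silyl ether from step 23
Product: 32 CNP0126182.2, (2S,3S)-6-methyl-2-[(1S,3aR,5R,7S,8R,8aR)-1,5,8-trihydroxy-1-methyl-4-methylidene-1,3a,4,5,6,7,8,8a-octahydroazulen-7-yl]hept-5-en-3-yl acetate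
Conditions: HF·pyridine, pyridine, THF, 0 °C to rt
Reagents that add atoms: none
Why: Fluoride-mediated cleavage of the tertiary triethylsilyl ether under buffered conditions that spare the acetate and the tertiary allylic alcohol.

## Compound list

1 | 2-methylcyclopent-2-en-1-one | CC1=CCCC1=O | starting material
2 | (R)-2-methylcyclopent-2-en-1-ol | O[C@@H]1CCC=C1C | intermediate
3 | (1R,2R,5S)-1-methyl-6-oxabicyclo[3.1.0]hexan-2-ol | O[C@@H]1CC[C@@H]2O[C@]12C | intermediate
4 | (1S,5S)-1-methyl-6-oxabicyclo[3.1.0]hexan-2-one | O=C1CC[C@@H]2O[C@]12C | intermediate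
5 | (2S,3R)-2,3-dihydroxy-2-methylcyclopentan-1-one | O=C1CC[C@@H](O)[C@]1(C)O | intermediate
6 | (2S,3R)-2-methyl-2,3-bis(triethylsilyloxy)cyclopentan-1-one | O=C1CC[C@@H](O[Si](CC)(CC)CC)[C@]1(C)O[Si](CC)(CC)CC | intermediate
7 | (4R,5S)-5-methyl-4,5-bis(triethylsilyloxy)cyclopent-1-en-1-yl trifluoromethanesulfonate | O=S(=O)(OC1=CC[C@@H](O[Si](CC)(CC)CC)[C@]1(C)O[Si](CC)(CC)CC)C(F)(F)F | intermediate
8 | 4-methylpent-3-en-1-ol | CC(C)=CCCO | starting material
9 | 4-methylpent-3-enal | CC(C)=CCC=O | intermediate
10 | 2-[(2Z)-but-2-en-1-yl]-4,4,5,5-tetramethyl-1,3,2-dioxaborolane | C/C=C\CB1OC(C)(C)C(C)(C)O1 | starting material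
11 | (3S,4S)-3,7-dimethylocta-1,6-dien-4-ol | C=C[C@H](C)[C@H](CC=C(C)C)O | intermediate
12 | (3S,4S)-3,7-dimethylocta-1,6-dien-4-yl acetate | C=C[C@H](C)[C@H](CC=C(C)C)OC(C)=O | intermediate
13 | (3S,4S)-1-hydroxy-3,7-dimethyloct-6-en-4-yl acetate | OCC[C@H](C)[C@H](CC=C(C)C)OC(C)=O | intermediate
14 | (3S,4S)-3,7-dimethyl-1-oxooct-6-en-4-yl acetate | O=CC[C@H](C)[C@H](CC=C(C)C)OC(C)=O | intermediate
15 | chloroacetone | CC(=O)CCl | starting material
16 | dimethyl(2-oxopropyl)sulfonium chloride | CC(=O)C[S+](C)C.[Cl-] | intermediate
17 | C5 allylic alcohol, (3S,4S)-1-hydroxy-3,7-dimethyl-1-[(4R,5R)-5-methyl-4,5-bis(triethylsilyloxy)cyclopent-1-en-1-yl]oct-6-en-4-yl acetate, both C5 epimers | OC(C[C@H](C)[C@H](CC=C(C)C)OC(C)=O)C1=CC[C@@H](O[Si](CC)(CC)CC)[C@]1(C)O[Si](CC)(CC)CC | intermediate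
18 | enone, (3S,4S)-3,7-dimethyl-1-[(4R,5R)-5-methyl-4,5-bis(triethylsilyloxy)cyclopent-1-en-1-yl]-1-oxooct-6-en-4-yl acetate | O=C(C[C@H](C)[C@H](CC=C(C)C)OC(C)=O)C1=CC[C@@H](O[Si](CC)(CC)CC)[C@]1(C)O[Si](CC)(CC)CC | intermediate
19 | dimethylsulfonium 2-oxopropylide | CC(=O)[CH-][S+](C)C | intermediate (not isolated)
20 | cyclopropyl diketone, (3S,4S)-1-[6-exo-acetyl-2-methyl-2,3-bis(triethylsilyloxy)bicyclo[3.1.0]hexan-1-yl]-3,7-dimethyl-1-oxooct-6-en-4-yl acetate, cyclopropane syn to the C10 oxygen | CC(=O)[C@H]1[C@@H]2C[C@@H](O[Si](CC)(CC)CC)[C@](C)(O[Si](CC)(CC)CC)[C@]12C(=O)C[C@H](C)[C@H](CC=C(C)C)OC(C)=O | intermediate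
21 | C9 alcohol, (3S,4S)-1-[6-exo-acetyl-3-hydroxy-2-methyl-2-(triethylsilyloxy)bicyclo[3.1.0]hexan-1-yl]-3,7-dimethyl-1-oxooct-6-en-4-yl acetate | CC(=O)[C@H]1[C@@H]2C[C@@H](O)[C@](C)(O[Si](CC)(CC)CC)[C@]12C(=O)C[C@H](C)[C@H](CC=C(C)C)OC(C)=O | intermediate
22 | alkene diketone, (3S,4S)-1-[6-exo-acetyl-2-methyl-2-(triethylsilyloxy)bicyclo[3.1.0]hex-3-en-1-yl]-3,7-dimethyl-1-oxooct-6-en-4-yl acetate | CC(=O)[C@H]1[C@@H]2C=C[C@](C)(O[Si](CC)(CC)CC)[C@]12C(=O)C[C@H](C)[C@H](CC=C(C)C)OC(C)=O | intermediate
23 | cis-bis(silyloxyvinyl)cyclopropane, (1Z,3S,4S)-1-(tert-butyldimethylsilyloxy)-1-{6-exo-[1-(tert-butyldimethylsilyloxy)ethenyl]-2-methyl-2-(triethylsilyloxy)bicyclo[3.1.0]hex-3-en-1-yl}-3,7-dimethylocta-1,6-dien-4-yl acetate | C=C(O[Si](C)(C)C(C)(C)C)[C@H]1[C@@H]2C=C[C@](C)(O[Si](CC)(CC)CC)[C@]12/C(O[Si](C)(C)C(C)(C)C)=C/[C@H](C)[C@H](CC=C(C)C)OC(C)=O | intermediate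
24 | hydroazulene bis(enol silane), (2S,3S)-2-[5,8-bis(tert-butyldimethylsilyloxy)-1-methyl-1-(triethylsilyloxy)-1,3a,6,7-tetrahydroazulen-7-yl]-6-methylhept-5-en-3-yl acetate, C4, C7, C10 as in the target | CC(C)(C)[Si](C)(C)OC1=C[C@@H]2C=C[C@](C)(O[Si](CC)(CC)CC)C2=C(O[Si](C)(C)C(C)(C)C)[C@H]([C@H](C)[C@H](CC=C(C)C)OC(C)=O)C1 | intermediate
25 | Mannich base, C1 dimethylaminomethyl C2 ketone (C1 epimers) with C5=C6 enol silane | CN(C)CC1C(=O)C[C@@H]([C@H](C)[C@H](CC=C(C)C)OC(C)=O)C(O[Si](C)(C)C(C)(C)C)=C2[C@H]1C=C[C@]2(C)O[Si](CC)(CC)CC | intermediate (not isolated)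
26 | methiodide of 25, C1 trimethylammoniomethyl C2 ketone iodide | C[N+](C)(C)CC1C(=O)C[C@@H]([C@H](C)[C@H](CC=C(C)C)OC(C)=O)C(O[Si](C)(C)C(C)(C)C)=C2[C@H]1C=C[C@]2(C)O[Si](CC)(CC)CC.[I-] | intermediate (not isolated)
27 | methylene enone, (2S,3S)-2-[8-(tert-butyldimethylsilyloxy)-1-methyl-4-methylidene-5-oxo-1-(triethylsilyloxy)-1,3a,4,5,6,7-hexahydroazulen-7-yl]-6-methylhept-5-en-3-yl acetate | C=C1C(=O)C[C@@H]([C@H](C)[C@H](CC=C(C)C)OC(C)=O)C(O[Si](C)(C)C(C)(C)C)=C2[C@H]1C=C[C@]2(C)O[Si](CC)(CC)CC | intermediate
28 | allylic alcohol, (2S,3S)-2-[8-(tert-butyldimethylsilyloxy)-5-hydroxy-1-methyl-4-methylidene-1-(triethylsilyloxy)-1,3a,4,5,6,7-hexahydroazulen-7-yl]-6-methylhept-5-en-3-yl acetate, C2 hydroxyl β | C=C1[C@H](O)C[C@@H]([C@H](C)[C@H](CC=C(C)C)OC(C)=O)C(O[Si](C)(C)C(C)(C)C)=C2[C@H]1C=C[C@]2(C)O[Si](CC)(CC)CC | intermediate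
29 | cis-fused C5 ketone (H6 β), C6 epimer of 30 | C=C1[C@H](O)C[C@@H]([C@H](C)[C@H](CC=C(C)C)OC(C)=O)C(=O)[C@@H]2[C@H]1C=C[C@]2(C)O[Si](CC)(CC)CC | intermediate (not isolated)
30 | trans-fused C5 ketone (H6 α), (2S,3S)-2-[5-hydroxy-1-methyl-4-methylidene-8-oxo-1-(triethylsilyloxy)-1,3a,4,5,6,7,8,8a-octahydroazulen-7-yl]-6-methylhept-5-en-3-yl acetate | C=C1[C@H](O)C[C@@H]([C@H](C)[C@H](CC=C(C)C)OC(C)=O)C(=O)[C@H]2[C@H]1C=C[C@]2(C)O[Si](CC)(CC)CC | intermediate
31 | C10 triethylsilyl ether of the target, (2S,3S)-2-[5,8-dihydroxy-1-methyl-4-methylidene-1-(triethylsilyloxy)-1,3a,4,5,6,7,8,8a-octahydroazulen-7-yl]-6-methylhept-5-en-3-yl acetate | C=C1[C@H](O)C[C@@H]([C@H](C)[C@H](CC=C(C)C)OC(C)=O)[C@@H](O)[C@H]2[C@H]1C=C[C@]2(C)O[Si](CC)(CC)CC | intermediate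
32 | CNP0126182.2, (2S,3S)-6-methyl-2-[(1S,3aR,5R,7S,8R,8aR)-1,5,8-trihydroxy-1-methyl-4-methylidene-1,3a,4,5,6,7,8,8a-octahydroazulen-7-yl]hept-5-en-3-yl acetate | C=C1[C@H](O)C[C@@H]([C@H](C)[C@H](CC=C(C)C)OC(C)=O)[C@@H](O)[C@H]2[C@H]1C=C[C@]2(C)O | target

## Step count and least certain steps

Total: 24 steps (ring fragment 6, chain 5, ylide salt 1, union and endgame 12). Longest linear sequence: 18 steps (steps 1–6 and 13–24).

Step 19 (key step). The rearrangement may be slow, because in the boat the silyloxy group on C5 is pressed against the substituents on the neighbouring quaternary C10; prolonged heating would then erode the enol ethers, and any E enol ether carried over from step 18 would lead to the C4 epimer. The fallback sets out from 22 and returns at 31. The acetyl group of 22, the less hindered ketone, is silylated first with one equivalent of TBSOTf/Et3N and the C5 ketone then with TMSOTf/Et3N, giving the mixed bis(enol silane) F1, whose smaller C5 silyl group should lower the barrier; its Cope rearrangement gives the hydroazulene F2. A trimethylsilyl enol ether would not survive the Mannich and reduction steps, so the order of the endgame is reversed. Buffered aqueous acetic acid cleaves only the C5 enol ether to the cis-fused ketone F3, DBU equilibrates it to the trans-fused ketone F4, and LiBH(s-Bu)3 gives the C5 alcohol F5. The C1=C2 tert-butyldimethylsilyl enol ether is then taken through the Mannich sequence (Mannich base F6, methiodide F7) to the methylene enone F8, and reduction with the (S)-CBS catalyst and catecholborane gives 31.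

Step 15. Facial selectivity may be poor and the addition slow: C10 carries a substituent on each face of the enone, the preference for the α face rests on the smaller effective size of the silyloxy oxygen and on the C9 group, and a stabilised ylide is a weak nucleophile toward a hindered α-substituted enone. The fallback sets out from 18 and returns at 20. HF·pyridine removes both triethylsilyl groups to give the enone diol F9, in which the free C10 hydroxyl can hydrogen-bond to the C5 carbonyl; this activates the enone and holds the oxygen in its plane, so that only the C10 methyl group projects over the β face. Cyclopropanation with ylide 19 then gives the diol diketone F10, and TESOTf/2,6-lutidine restores both silyl ethers to give 20.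

Step 21. Catalyst and substrate may be mismatched: the (S)-catalyst has to deliver hydride to the α face of C2, whereas the ring may favour attack on the β face between the pseudo-axial H4 and H7, so the diastereoselectivity could be low. The fallback sets out from 27 and returns at 28. Luche reduction (NaBH4, CeCl3·7H2O, MeOH, −78 °C) is run under substrate control; if it gives the C2 epimer F11, Mitsunobu inversion with chloroacetic acid (PPh3, diisopropyl azodicarboxylate) gives the 2R chloroacetate F12, which thiourea cleaves in the presence of the acetate to give 28.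

Step 22. The equilibration may be incomplete or unselective: the preference for the trans-fused ketone is an expectation from conformational analysis, C4 is also α to the ketone and could epimerise, and the C5–C6 enolate can expel the allylic C10 silanolate by E1cB. The fallback sets out from 28 and returns at 32. Excess Bu4NF/AcOH removes the enol silane and the C10 triethylsilyl group together to give the cis-fused hydroxy ketone F13, whose free tertiary hydroxyl is a much poorer leaving group; brief treatment with Et3N or catalytic DBU equilibrates it to the trans-fused hydroxy ketone F14, and LiBH(s-Bu)3 then gives 32 directly.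

Step 23. Facial selectivity may be eroded by the C2 oxygen: if it is pseudo-axial it lies across the ring over the β face of C5 (it may even close a transannular hemiketal) and can push the bulky hydride to the α face; warming would also expose the acetate to reduction or to acyl transfer onto the new alkoxide. The fallback sets out from 30 and returns at 31 and makes no new compound: Me4NBH(OAc)3 in AcOH/MeCN at −20 °C binds to the C2 hydroxyl and delivers hydride across the ring to the β face of C5, turning the same proximity into the controlling element.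

## Further compounds

F1 | step 19 | mixed bis(enol silane), C2 tert-butyldimethylsilyl and C5 trimethylsilyl (Z) analogue of 23 | C=C(O[Si](C)(C)C(C)(C)C)[C@H]1[C@@H]2C=C[C@](C)(O[Si](CC)(CC)CC)[C@]12/C(O[Si](C)(C)C)=C/[C@H](C)[C@H](CC=C(C)C)OC(C)=O
F2 | step 19 | hydroazulene with C1=C2 tert-butyldimethylsilyl and C5=C6 trimethylsilyl enol ethers | CC(C)(C)[Si](C)(C)OC1=C[C@@H]2C=C[C@](C)(O[Si](CC)(CC)CC)C2=C(O[Si](C)(C)C)[C@H]([C@H](C)[C@H](CC=C(C)C)OC(C)=O)C1
F3 | step 19 | cis-fused C5 ketone (H6 β) with C1=C2 tert-butyldimethylsilyl enol ether | CC(C)(C)[Si](C)(C)OC1=C[C@@H]2C=C[C@](C)(O[Si](CC)(CC)CC)[C@@H]2C(=O)[C@H]([C@H](C)[C@H](CC=C(C)C)OC(C)=O)C1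
F4 | step 19 | trans-fused C5 ketone (H6 α) with C1=C2 tert-butyldimethylsilyl enol ether | CC(C)(C)[Si](C)(C)OC1=C[C@@H]2C=C[C@](C)(O[Si](CC)(CC)CC)[C@H]2C(=O)[C@H]([C@H](C)[C@H](CC=C(C)C)OC(C)=O)C1
F5 | step 19 | C5 α-alcohol with C1=C2 tert-butyldimethylsilyl enol ether | CC(C)(C)[Si](C)(C)OC1=C[C@@H]2C=C[C@](C)(O[Si](CC)(CC)CC)[C@H]2[C@H](O)[C@H]([C@H](C)[C@H](CC=C(C)C)OC(C)=O)C1
F6 | step 19 | Mannich base, C1 dimethylaminomethyl C2 ketone with free C5 hydroxyl (C1 epimers) | CN(C)CC1C(=O)C[C@@H]([C@H](C)[C@H](CC=C(C)C)OC(C)=O)[C@@H](O)[C@H]2[C@H]1C=C[C@]2(C)O[Si](CC)(CC)CC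
F7 | step 19 | methiodide of F6 | C[N+](C)(C)CC1C(=O)C[C@@H]([C@H](C)[C@H](CC=C(C)C)OC(C)=O)[C@@H](O)[C@H]2[C@H]1C=C[C@]2(C)O[Si](CC)(CC)CC.[I-]
F8 | step 19 | methylene enone with free C5 α-hydroxyl and C10 triethylsilyl ether | C=C1C(=O)C[C@@H]([C@H](C)[C@H](CC=C(C)C)OC(C)=O)[C@@H](O)[C@H]2[C@H]1C=C[C@]2(C)O[Si](CC)(CC)CC
F9 | step 15 | enone diol, bis-desilylated 18 | O=C(C[C@H](C)[C@H](CC=C(C)C)OC(C)=O)C1=CC[C@@H](O)[C@]1(C)O
F10 | step 15 | cyclopropyl diketone diol, bis-desilylated 20 | CC(=O)[C@H]1[C@@H]2C[C@@H](O)[C@](C)(O)[C@]12C(=O)C[C@H](C)[C@H](CC=C(C)C)OC(C)=O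
F11 | step 21 | C2 epimer of 28 (hydroxyl α) | C=C1[C@@H](O)C[C@@H]([C@H](C)[C@H](CC=C(C)C)OC(C)=O)C(O[Si](C)(C)C(C)(C)C)=C2[C@H]1C=C[C@]2(C)O[Si](CC)(CC)CC
F12 | step 21 | C2 chloroacetate of 28 (2R) | C=C1[C@H](OC(=O)CCl)C[C@@H]([C@H](C)[C@H](CC=C(C)C)OC(C)=O)C(O[Si](C)(C)C(C)(C)C)=C2[C@H]1C=C[C@]2(C)O[Si](CC)(CC)CC
F13 | step 22 | cis-fused C5 ketone with free C2 and C10 hydroxyls | C=C1[C@H](O)C[C@@H]([C@H](C)[C@H](CC=C(C)C)OC(C)=O)C(=O)[C@@H]2[C@H]1C=C[C@]2(C)O
F14 | step 22 | trans-fused C5 ketone with free C2 and C10 hydroxyls | C=C1[C@H](O)C[C@@H]([C@H](C)[C@H](CC=C(C)C)OC(C)=O)C(=O)[C@H]2[C@H]1C=C[C@]2(C)O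
F0 | step 23 | none | none
A1 | alternative 1 | trans-fused hydroazulene with C1 exocyclic methylene, C9/C10 acetonide, C5 silyl ether and silyl-protected C12 hydroxymethyl | C=C1CC[C@@H]([C@H](C)CO[Si](c4ccccc4)(c4ccccc4)C(C)(C)C)[C@@H](O[Si](C)(C)C(C)(C)C)[C@H]2[C@H]1C[C@@H]3OC(C)(C)O[C@]23C
A2 | alternative 2 | cis-fused tricyclic ethyl acetal with C11 attached to C4 | C=C1[C@H](O[Si](C)(C)C(C)(C)C)C[C@@H]([C@H](C)[C@H](OCC)O3)[C@@H]3[C@H]2[C@H]1C=C[C@]2(C)O[Si](CC)(CC)CC
A3 | alternative 3 | tricyclic cis-fused α-methylene-γ-lactone (C5–O–C12) | C=C1[C@H](O[Si](C)(C)C(C)(C)C)C[C@@H](C(=C)C(=O)O3)[C@@H]3[C@H]2[C@H]1C=C[C@]2(C)O[Si](CC)(CC)CC
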